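**Retrosynthetic overview**
- The target is epicatechin-(4β→8)-epigallocatechin 3-O-gallate; the last step is global hydrogenolysis of its trideca-O-benzyl ether.
- Key disconnection: the interflavan C4–C8 bond, cut into two electrophiles, an upper-unit C4 ether and a lower-unit C8 bromide. In the forward direction C4, normally the flavan-4-yl cation (quinone-methide acceptor), reacts with reversed polarity as a reductively generated flavan-4-yl donor (a homoenolate-type d3 equivalent of the ring A quinone methide) under nickel catalysis, and C4 is set trans to O3 in the same step.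
- Upper partner: (−)-epicatechin, perbenzylation, then DDQ oxidation at C4. Lower partner: (−)-epigallocatechin, benzylation of the five phenols, C8 bromination, then esterification of the 3-OH with tri-O-benzylgallic acid.
- Rings: none is built. Both chroman systems, the catechol, pyrogallol and galloyl rings and five of the six stereocentres come intact from the two natural flavan-3-ols and the gallic acid derivative; only C4 is created.

Assumption: (−)-epicatechin and (−)-epigallocatechin of natural (2R,3R) configuration are bought as single enantiomers, and 3,4,5-tris(benzyloxy)benzoic acid is bought as such.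

**Route**

Step 1
Reactants: 1 (−)-epicatechin; 2 benzyl bromide
Product: 3 penta-O-benzyl-(−)-epicatechin
Conditions: NaH (5.5 equiv), benzyl bromide (5.5 equiv), DMF, −20 °C → rt, 16 h
Reagents that add atoms: benzyl bromide, BrCc1ccccc1
Why: Williamson etherification of the four phenoxides and the C3 alkoxide caps every hydroxyl without touching C2 or C3, which are kept from the natural product.

Step 2
Reactants: 3 penta-O-benzyl-(−)-epicatechin; 4 2-ethoxyethanol
Product: 5 (2R,3R,4S)-3,5,7-tris(benzyloxy)-2-[3,4-bis(benzyloxy)phenyl]-4-(2-ethoxyethoxy)chromane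
Conditions: DDQ (2 equiv), 2-ethoxyethanol (5 equiv), CH2Cl2, rt, 2 h
Reagents that add atoms: 2-ethoxyethanol, CCOCCO
Why: DDQ benzylic oxidation (hydride abstraction at C4, activated by the three ring A oxygens) gives the C4 cation, which the alcohol traps trans to the 3-OBn group in an oxidative benzylic etherification well known for benzylated flavan-3-ols; the 4β configuration made here is provisional and is reset in step 6.

Step 3
Reactants: 6 (−)-epigallocatechin; 2 benzyl bromide
Product: 7 5,7,3',4',5'-penta-O-benzyl-(−)-epigallocatechin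
Conditions: benzyl bromide (5.5 equiv), K2CO3 (6 equiv), degassed DMF, N2, 0 °C → rt, 24 h
Reagents that add atoms: benzyl bromide, BrCc1ccccc1
Why: Williamson etherification under carbonate conditions alkylates only the five phenoxides, because the secondary 3-OH is not deprotonated and stays free for the later esterification; C2 and C3 come from the natural product and are untouched.

Step 4
Reactants: 7 5,7,3',4',5'-penta-O-benzyl-(−)-epigallocatechin; 8 N-bromosuccinimide
Product: 9 8-bromo-5,7,3',4',5'-penta-O-benzyl-(−)-epigallocatechin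
Conditions: NBS (1.0 equiv), CH2Cl2, −78 °C → −20 °C, dark
Reagents that add atoms: N-bromosuccinimide, O=C1CCC(=O)N1Br
Why: Electrophilic aromatic bromination goes to ring A, the ring activated by three oxygens, and there to C8 rather than C6, the selectivity established at low temperature for 5,7-di-O-benzyl flavan-3-ols with a free 3-OH; the tribenzyloxyphenyl ring is less activated and no stereocentre is involved.

Step 5
Reactants: 9 8-bromo-5,7,3',4',5'-penta-O-benzyl-(−)-epigallocatechin; 10 3,4,5-tris(benzyloxy)benzoic acid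
Product: 11 8-bromo-octa-O-benzyl-(−)-epigallocatechin 3-O-gallate
Conditions: 10 (1.3 equiv), DCC (1.5 equiv), DMAP (0.3 equiv), CH2Cl2, 0 °C → rt, 16 h
Reagents that add atoms: 3,4,5-tris(benzyloxy)benzoic acid, OC(=O)c1cc(OCc2ccccc2)c(OCc2ccccc2)c(OCc2ccccc2)c1
Why: Steglich esterification (O-acylisourea, then the acylpyridinium ion) acylates the axial 3-OH on oxygen, so the C3–O bond is never broken and the 3R configuration is retained; the aryl bromide and the benzyl ethers are inert.

Step 6
Reactants: 5 (2R,3R,4S)-3,5,7-tris(benzyloxy)-2-[3,4-bis(benzyloxy)phenyl]-4-(2-ethoxyethoxy)chromane; 11 8-bromo-octa-O-benzyl-(−)-epigallocatechin 3-O-gallate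
Product: 13 trideca-O-benzyl epicatechin-(4β→8)-epigallocatechin 3-O-gallate, via C4 chloride 12 (not isolated)
Conditions: 5 (1.5 equiv), 11 (1.0 equiv), TMSCl (2 equiv, slow addition), NiBr2(dme) (15 mol %), 4,4'-di-tert-butyl-2,2'-bipyridine (20 mol %), Mn powder (3 equiv), DMA–THF 1:1, 0 °C → rt, 16 h; aqueous NH4Cl work-up
Reagents that add atoms: none
Why: Proposed new method: a nickel-catalysed reductive cross-electrophile coupling in which TMSCl converts the C4 ether of 5 into chloride 12, low-valent nickel abstracts the chloride to give the ring-A-stabilised C4 radical (the polarity-reversed flavan-4-yl donor), the aryl–nickel bromide formed from 11 and zerovalent nickel captures this radical, and reductive elimination from trivalent nickel forms the C4–C8 bond on the face anti to the pseudo-axial 3-OBn group and the 2-aryl group, which sets C4 as 4β (3,4-trans, 4R); the closest known reactions are nickel/bipyridine reductive couplings of secondary benzylic chlorides, acetals (activated by TMSCl) and glycosyl halides with aryl halides, the last giving 1,2-trans C-aryl glycosides.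

Step 7
Reactants: 13 trideca-O-benzyl epicatechin-(4β→8)-epigallocatechin 3-O-gallate
Product: 14 epicatechin-(4β→8)-epigallocatechin 3-O-gallate (CNP0246304.2)
Conditions: H2 (1 atm), Pd(OH)2/C (20 wt %), THF–MeOH–H2O 20:20:1, rt, 12 h; filter under N2, lyophilise
Reagents that add atoms: none
Why: Catalytic hydrogenolysis of all thirteen benzyl ethers (twelve aryl benzyl ethers and the 3-O-benzyl ether) under neutral conditions leaves the gallate ester, the interflavan bond and all six stereocentres intact.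

**Compound list**

1 | (−)-epicatechin, (2R,3R)-2-(3,4-dihydroxyphenyl)chromane-3,5,7-triol | O[C@@H]1Cc2c(O)cc(O)cc2O[C@@H]1c1ccc(O)c(O)c1 | starting material

2 | benzyl bromide | BrCc1ccccc1 | starting material

3 | penta-O-benzyl-(−)-epicatechin, (2R,3R)-3,5,7-tris(benzyloxy)-2-[3,4-bis(benzyloxy)phenyl]chromane | C1c2c(OCc3ccccc3)cc(OCc3ccccc3)cc2O[C@H](c2ccc(OCc3ccccc3)c(OCc3ccccc3)c2)[C@@H]1OCc1ccccc1 | intermediate

4 | 2-ethoxyethanol | CCOCCO | starting material

5 | (2R,3R,4S)-3,5,7-tris(benzyloxy)-2-[3,4-bis(benzyloxy)phenyl]-4-(2-ethoxyethoxy)chromane (4β-alkoxy, 2,3-cis-3,4-trans) | CCOCCO[C@H]1c2c(OCc3ccccc3)cc(OCc3ccccc3)cc2O[C@H](c2ccc(OCc3ccccc3)c(OCc3ccccc3)c2)[C@@H]1OCc1ccccc1 | intermediate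

6 | (−)-epigallocatechin, (2R,3R)-2-(3,4,5-trihydroxyphenyl)chromane-3,5,7-triol | O[C@@H]1Cc2c(O)cc(O)cc2O[C@@H]1c1cc(O)c(O)c(O)c1 | starting material

7 | 5,7,3',4',5'-penta-O-benzyl-(−)-epigallocatechin, (2R,3R)-5,7-bis(benzyloxy)-2-[3,4,5-tris(benzyloxy)phenyl]chroman-3-ol | O[C@@H]1Cc2c(OCc3ccccc3)cc(OCc3ccccc3)cc2O[C@@H]1c1cc(OCc2ccccc2)c(OCc2ccccc2)c(OCc2ccccc2)c1 | intermediate

8 | N-bromosuccinimide | O=C1CCC(=O)N1Br | starting material

9 | 8-bromo-5,7,3',4',5'-penta-O-benzyl-(−)-epigallocatechin, (2R,3R)-5,7-bis(benzyloxy)-8-bromo-2-[3,4,5-tris(benzyloxy)phenyl]chroman-3-ol | O[C@@H]1Cc2c(OCc3ccccc3)cc(OCc3ccccc3)c(Br)c2O[C@@H]1c1cc(OCc2ccccc2)c(OCc2ccccc2)c(OCc2ccccc2)c1 | intermediate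

10 | 3,4,5-tris(benzyloxy)benzoic acid (tri-O-benzylgallic acid) | OC(=O)c1cc(OCc2ccccc2)c(OCc2ccccc2)c(OCc2ccccc2)c1 | starting material

11 | 8-bromo-octa-O-benzyl-(−)-epigallocatechin 3-O-gallate, (2R,3R)-5,7-bis(benzyloxy)-8-bromo-2-[3,4,5-tris(benzyloxy)phenyl]chroman-3-yl 3,4,5-tris(benzyloxy)benzoate | O=C(O[C@@H]1Cc2c(OCc3ccccc3)cc(OCc3ccccc3)c(Br)c2O[C@@H]1c1cc(OCc2ccccc2)c(OCc2ccccc2)c(OCc2ccccc2)c1)c1cc(OCc2ccccc2)c(OCc2ccccc2)c(OCc2ccccc2)c1 | intermediate

12 | C4 chloride, (2R,3S,4S)-3,5,7-tris(benzyloxy)-2-[3,4-bis(benzyloxy)phenyl]-4-chlorochromane (4β-chloride drawn; labile at C4 through its ion pair) | Cl[C@H]1c2c(OCc3ccccc3)cc(OCc3ccccc3)cc2O[C@H](c2ccc(OCc3ccccc3)c(OCc3ccccc3)c2)[C@@H]1OCc1ccccc1 | intermediate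

13 | trideca-O-benzyl epicatechin-(4β→8)-epigallocatechin 3-O-gallate, (2R,3R)-5,7-bis(benzyloxy)-8-[(2R,3R,4R)-3,5,7-tris(benzyloxy)-2-[3,4-bis(benzyloxy)phenyl]chroman-4-yl]-2-[3,4,5-tris(benzyloxy)phenyl]chroman-3-yl 3,4,5-tris(benzyloxy)benzoate | O=C(O[C@@H]1Cc2c(OCc3ccccc3)cc(OCc3ccccc3)c([C@H]3c4c(OCc5ccccc5)cc(OCc5ccccc5)cc4O[C@H](c4ccc(OCc5ccccc5)c(OCc5ccccc5)c4)[C@@H]3OCc3ccccc3)c2O[C@@H]1c1cc(OCc2ccccc2)c(OCc2ccccc2)c(OCc2ccccc2)c1)c1cc(OCc2ccccc2)c(OCc2ccccc2)c(OCc2ccccc2)c1 | intermediate

14 | epicatechin-(4β→8)-epigallocatechin 3-O-gallate, (2R,3R)-8-[(2R,3R,4R)-2-(3,4-dihydroxyphenyl)-3,5,7-trihydroxychroman-4-yl]-5,7-dihydroxy-2-(3,4,5-trihydroxyphenyl)chroman-3-yl 3,4,5-trihydroxybenzoate | O=C(O[C@@H]1Cc2c(O)cc(O)c([C@H]3c4c(O)cc(O)cc4O[C@H](c4ccc(O)c(O)c4)[C@@H]3O)c2O[C@@H]1c1cc(O)c(O)c(O)c1)c1cc(O)c(O)c(O)c1 | target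

**Totals**

Total step count: 7. Longest linear sequence: 5 steps (steps 3, 4, 5, 6, 7); the epicatechin branch (steps 1, 2, 6, 7) is 4 steps long.

**Steps most likely to fail**

Step 6 (the interflavan coupling) is the main risk. It must join a peri-substituted secondary benzylic radical to an aryl–nickel species flanked by two ortho oxygens. Ionised chloride 12 can instead be captured in a Friedel–Crafts sense by free ring A positions, and the radical can dimerise or be reduced.

Step 3 (benzylation of the five phenols of 6) can suffer from air oxidation of the pyrogallol phenoxides, C-benzylation of ring A and base-induced epimerisation at C2. The fallback sets out from 6 and never lets free polyphenolate accumulate. Ac2O in pyridine gives hexa-O-acetyl-(−)-epigallocatechin F1. A one-pot deacetylation–benzylation follows (K2CO3, MeOH 10 equiv, benzyl bromide 2 in excess, DMF, 0 °C → rt). Each phenoxide is benzylated as soon as methanolysis unmasks it. The 3-acetate is methanolysed as well, and the secondary alcohol it leaves is not alkylated by carbonate. It comes back to the route at 7.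

Step 2 (DDQ oxidation of the fully benzylated 3) may be slow or over-oxidise, because the precedent is strongest for substrates with a free 3-OH. The fallback changes the order of protection and oxidation and sets out from 1. K2CO3 and benzyl bromide 2 in DMF give 5,7,3',4'-tetra-O-benzyl-(−)-epicatechin F2. DDQ with 2-ethoxyethanol 4 in CH2Cl2 gives (2R,3R,4S)-5,7-bis(benzyloxy)-2-[3,4-bis(benzyloxy)phenyl]-4-(2-ethoxyethoxy)chroman-3-ol F3. O3-benzylation (NaH, 2, DMF, 0 °C) then brings it back to the route at 5.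

**Further compounds**

F1 | step 3 | hexa-O-acetyl-(−)-epigallocatechin, (2R,3R)-5,7-diacetoxy-2-(3,4,5-triacetoxyphenyl)chroman-3-yl acetate | CC(=O)O[C@@H]1Cc2c(OC(C)=O)cc(OC(C)=O)cc2O[C@@H]1c1cc(OC(C)=O)c(OC(C)=O)c(OC(C)=O)c1

F2 | step 2 | 5,7,3',4'-tetra-O-benzyl-(−)-epicatechin, (2R,3R)-5,7-bis(benzyloxy)-2-[3,4-bis(benzyloxy)phenyl]chroman-3-ol | C1c2c(OCc3ccccc3)cc(OCc3ccccc3)cc2O[C@H](c2ccc(OCc3ccccc3)c(OCc3ccccc3)c2)[C@@H]1O

F3 | step 2 | (2R,3R,4S)-5,7-bis(benzyloxy)-2-[3,4-bis(benzyloxy)phenyl]-4-(2-ethoxyethoxy)chroman-3-ol | CCOCCO[C@H]1c2c(OCc3ccccc3)cc(OCc3ccccc3)cc2O[C@H](c2ccc(OCc3ccccc3)c(OCc3ccccc3)c2)[C@@H]1O
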